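Late in the theta run the target stands still. You have to say what that standstill means for the flask, which has the same charge and temperature, at 2.5 h.

| setting | theta | gamma | flask |
|---|---|---|---|
| starting material | 0.020 M | 0.020 M | 0.020 M |
| reagent | 0.014 M | 0.014 M | 0.0140 M |
| second substrate | 0.020 M | 0.020 M | 0.0200 M |
| free catalyst | 11 µM | 11 µM | 11 µM |
| temperature | 80 °C | 75 °C | 80 °C |
| remark | the very flask that is asked about, followed so far | run made earlier |  |
| time |  |  | 2.5 h |

| run | time / min | target / % |
|---|---|---|
| theta | 10.0 | 29.6 |
| theta | 30.0 | 35.7 |
| theta | 60.0 | 36.8 |
| theta | 80.0 | 38.3 |
| theta | 120 | 38.4 |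
| gamma | 10.0 | 29.1 |
| gamma | 30.0 | 37.8 |
| gamma | 60.0 | 40.8 |
| gamma | 80.0 | 39.7 |
| gamma | 120 | 40.4 |

(scatter of a reading: 1 percentage point)

- winter: at 2.5 h add reagent, 50.0% of the amount charged, then wait 2.5 h
- midnight: at 2.5 h take out 90% of the target then present, then wait 2.5 h
- autumn: at 2.5 h raise the temperature by 10 K, then wait 2.5 h
- dusk: change nothing and wait 2.5 h more
- dawn: at 2.5 h add free catalyst, 100% of the amount charged, then wait 2.5 h

- target that was removed still counts
- the numbers in the tables scatter with a standard deviation of 1 percentage point
- additions bring no volume worth counting

- target, in percent of the starting material first charged, at 2.5 h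
- the remedy with the largest gain of target, or "none" below 2 percentage points (winter / midnight / autumn / dusk / dawn / none)
- target present, with what was taken out counted in, in percent of the starting material first charged, after winter
- target present, with what was taken out counted in, in percent of the starting material first charged, after dawn

1. Here is the puzzle. In the theta run, the reagent charged allows 70.0% of target, yet the last reading is 38.4%, and 61.6% of the starting material has not become target.

2. Now count turnovers. Let N, the turnover number, be the target made per catalyst charged: at the last reading of the theta run N = 698.

3. Next compare paces. By the readings, each catalyst turned over at 53.8 min⁻¹ on average in the first 10.0 min of the theta run, but at 0.545 min⁻¹ from 30.0 min to 120 min. I therefore read the stop in the theta run as a catalyst that quit working early, with part of the charge unused. The readings do not show how much reagent the second substrate took.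

4. Here is my reckoning. I take the pace of a catalyst to follow the product of starting material and reagent, so a fresh charge earns N times the share of that product still present. If each target used one reagent, and the second substrate used none, the share is 0.278. So I expect dawn to gain 11 percentage points or less. I hold the flask at about 38.4% now, and I expect no gain from winter.

5. The forecast says 38.6% now, dawn as the best remedy, 38.8% after winter and 51% after dawn: “Fresh catalyst gives a second burst.” Its dawn figure stands above my 49.4%.

The flask gives 37.1% now, dawn as the best remedy, 37.1% after winter and 43.3% after dawn.

    starting material + reagent + free catalyst → free catalyst + target (k = 5.00 × 10⁵ M⁻² min⁻¹, Ea = 36.0 kJ mol⁻¹)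
    second substrate + reagent + free catalyst → free catalyst + second product (k = 2.30 × 10⁵ M⁻² min⁻¹, Ea = 37.0 kJ mol⁻¹)
    starting material → decomposition product (k = 7.40 × 10⁻⁵ min⁻¹, Ea = 118 kJ mol⁻¹)
    free catalyst → spent catalyst (k = 0.0780 min⁻¹, Ea = 108 kJ mol⁻¹)
    (constants at 80 °C)

Under dawn, the second charge of catalyst in the flask earned 114 turnovers. With starting material at 62.2% and reagent at 19.6% at 150 min, N times their product is 85.2. Now take the neighbouring flask charged with 0.024 M of reagent. Scaling N by its reagent ratio of 1.71 gives 1200 turnovers. That flask made 1040 turnovers, which is 57.3% target at 150 min.

The readings are simulated on assumed constants; the scatter is artificial.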